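Ring A (C1 OMe, C2 H, C3 phenethyl, C4 OMe, C5 OMe, C6 hydroxyalkyl chain) is made from acyclic pieces. Its C1 and C5 oxygens sit 1,3 across C6 and C4 bears an oxygen beside C3, so the arene is a 2-alkyl-4-methoxy-5-phenethylcyclohexane-1,3-dione one dehydrogenation short. Cutting C3–C4 and C5–C6 gives an E-enone, which supplies C1, C2, C3 and C6 with both side chains and the free tertiary alcohol, and dimethyl methoxymalonate, which supplies C4 and C5. One Michael–Claisen operation forms both bonds and the carbocycle; decarboxylation, dehydrogenation via a bis-silyl dienol ether and O-methylation complete the route.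

Key step: step 3

Assumption: the hydroxy ketone used first is taken as purchased (it is also one acid-catalysed hydration away from 6-methylhept-5-en-2-one). All chiral intermediates are racemic or diastereomer mixtures, which is immaterial because the target is achiral. Ring-A numbering C1–C6 is used for the ring carbons of all intermediates.

Step 1
Reactants: 1 6-hydroxy-6-methylheptan-2-one; 2 3-phenylpropanal
Product: 3 3,9-dihydroxy-9-methyl-1-phenyldecan-5-one (racemic)
Conditions: LDA (2.2 equiv), THF, −78 °C; then 2 (1.1 equiv), −78 °C; aq. NH4Cl
Reagents that add atoms: none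
Why: Directed (kinetic) aldol addition: LDA first forms the lithium alkoxide of 1 and then removes a proton from the less hindered methyl group, and this enolate adds to aldehyde 2 at −78 °C; the new carbinol centre forms as a racemate and is removed in step 2.

Step 2
Reactants: 3 3,9-dihydroxy-9-methyl-1-phenyldecan-5-one
Product: 5 (E)-9-hydroxy-9-methyl-1-phenyldec-3-en-5-one, via secondary mesylate 4 (not isolated)
Conditions: MsCl (1.2 equiv), Et3N (4 equiv), CH2Cl2, 0 °C → rt
Reagents that add atoms: none
Why: Mesylation then E1cB elimination completes the aldol condensation: the secondary β-hydroxyl is sulfonylated much faster than the hindered tertiary alcohol, and the β-mesyloxy ketone eliminates under Et3N to the conjugated, thermodynamically preferred E-enone without any acid that could cyclise the hydroxy ketone.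

Step 3
Reactants: 5 (E)-9-hydroxy-9-methyl-1-phenyldec-3-en-5-one; 6 dimethyl methoxymalonate (1.3 equiv)
Product: 8 methyl 3-(3-hydroxy-3-methylbutyl)-1-methoxy-2,4-dioxo-6-(2-phenylethyl)cyclohexane-1-carboxylate (diastereomer mixture; partly enolised), via Michael adduct 7 (not isolated)
Conditions: NaOMe (1.5 equiv), MeOH, 0 °C → 65 °C; then AcOH to pH 5, 0 °C
Reagents that add atoms: none
Why: Methoxide generates the stabilised anion of 6, which adds in conjugate fashion to C3 of enone 5 (C3–C4 bond) to give adduct 7; the regenerated ketone then enolises towards its chain-bearing α'-methylene C6, which attacks one ester group and expels methoxide (C5–C6 bond). This is the malonate Michael–Claisen (dimedone-type) annulation of α,β-unsaturated ketones, applied here to a 2-substituted malonate and an α'-substituted ketone. The carbocycle of ring A closes in a 6-(enolendo)-exo-trig acyl substitution. The three sp3 centres C3, C4 and C6 arise without control as a diastereomer mixture, which does not matter because all are flattened on aromatisation. The step needs 1,4- over 1,2-addition, which the soft and reversibly adding malonate anion secures, and closure through C6 and not C2, which holds because only C6 gives a six-membered ring whereas C2 would give a cyclobutanone; O-acylation to an enol lactone is reversible in methoxide. Irreversible deprotonation of the acidic C6–H of the 1,3-dione should pull the sequence forward and also shield 8 from retro-Claisen cleavage.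

Step 4
Reactants: 8 methyl 3-(3-hydroxy-3-methylbutyl)-1-methoxy-2,4-dioxo-6-(2-phenylethyl)cyclohexane-1-carboxylate
Product: 10 2-(3-hydroxy-3-methylbutyl)-4-methoxy-5-(2-phenylethyl)cyclohexane-1,3-dione (diastereomer mixture; enolised), via β-keto acid 9 (not isolated)
Conditions: NaOH (2 M aq., 4 equiv), MeOH, 60 °C; then AcOH to pH 4, 50 °C
Reagents that add atoms: none
Why: Saponification and β-keto acid decarboxylation: hydroxide cleaves the methyl ester while the dione sits as its enolate and is protected from retro-Claisen attack, and acid 9 then loses CO2 through the cyclic six-membered transition state on warming at pH 4, which is too mild to cyclise the tertiary alcohol onto the dione or to ionise the C4 methoxy group; C4 is reprotonated without control.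

Step 5
Reactants: 10 2-(3-hydroxy-3-methylbutyl)-4-methoxy-5-(2-phenylethyl)cyclohexane-1,3-dione
Product: 11 6-methoxy-2-[3-methyl-3-(trimethylsilyloxy)butyl]-5-(2-phenylethyl)-1,3-bis(trimethylsilyloxy)cyclohexa-1,3-diene (double bonds C1=C2 and C5=C6 in ring-A numbering; diastereomer mixture; used crude)
Conditions: TMSOTf (3.6 equiv), Et3N (5 equiv), CH2Cl2, 0 °C → rt; pentane extraction, cold aq. NaHCO3 wash
Reagents that add atoms: trimethylsilyl trifluoromethanesulfonate, C[Si](C)(C)OS(=O)(=O)C(F)(F)F
Why: Soft enolisation of a cyclohexane-1,3-dione with TMSOTf/Et3N to its 1,3-bis(silyloxy)cyclohexa-1,3-diene is established chemistry, the tertiary alcohol is silylated in the same operation, and the excess amine keeps the medium non-acidic; the second deprotonation should favour the unhindered C2 methylene, and a regioisomeric diene enolised towards C4 would converge to the same arene in step 6.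

Step 6
Reactants: 11 6-methoxy-2-[3-methyl-3-(trimethylsilyloxy)butyl]-5-(2-phenylethyl)-1,3-bis(trimethylsilyloxy)cyclohexa-1,3-diene
Product: 13 2-(3-hydroxy-3-methylbutyl)-4-methoxy-5-(2-phenylethyl)benzene-1,3-diol, via tris-silyl arene 12 (not isolated)
Conditions: DDQ (1.05 equiv), 2,4,6-collidine (1.5 equiv), CH2Cl2, 0 °C; then citric acid, MeOH, rt; argon
Reagents that add atoms: none
Why: Quinone dehydrogenation of a cyclohexa-1,3-diene: DDQ abstracts hydride from the allylic, methoxy-stabilised C4–H (or from C3–H) and loss of the neighbouring proton aromatises ring A, the silyl ethers keeping the oxidisable p-methoxyphenol-type arene and the alcohol masked while oxidant is present, after which mild acid methanolysis removes all three TMS groups.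

Step 7
Reactants: 13 2-(3-hydroxy-3-methylbutyl)-4-methoxy-5-(2-phenylethyl)benzene-1,3-diol
Product: 14 4-[2,3,6-trimethoxy-4-(2-phenylethyl)phenyl]-2-methylbutan-2-ol (CNP0309409.0)
Conditions: MeI (4 equiv), K2CO3 (4 equiv), acetone, 56 °C, argon
Reagents that add atoms: iodomethane, CI
Why: Williamson ether synthesis: carbonate deprotonates only the two phenols, whose phenoxides are methylated by MeI, while the tertiary alcohol is too weakly acidic and too hindered to react.

Compound list
1 | 6-hydroxy-6-methylheptan-2-one | CC(=O)CCCC(C)(C)O | starting material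
2 | 3-phenylpropanal | O=CCCc1ccccc1 | starting material
3 | 3,9-dihydroxy-9-methyl-1-phenyldecan-5-one (racemic) | CC(C)(O)CCCC(=O)CC(O)CCc1ccccc1 | intermediate
4 | 9-hydroxy-9-methyl-5-oxo-1-phenyldecan-3-yl methanesulfonate (racemic) | CC(C)(O)CCCC(=O)CC(OS(C)(=O)=O)CCc1ccccc1 | intermediate (not isolated)
5 | (E)-9-hydroxy-9-methyl-1-phenyldec-3-en-5-one | CC(C)(O)CCCC(=O)/C=C/CCc1ccccc1 | intermediate
6 | dimethyl methoxymalonate (dimethyl 2-methoxypropanedioate) | COC(C(=O)OC)C(=O)OC | starting material
7 | dimethyl 2-(9-hydroxy-9-methyl-5-oxo-1-phenyldecan-3-yl)-2-methoxypropanedioate (racemic) | COC(=O)C(OC)(C(=O)OC)C(CCc1ccccc1)CC(=O)CCCC(C)(C)O | intermediate (not isolated)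
8 | methyl 3-(3-hydroxy-3-methylbutyl)-1-methoxy-2,4-dioxo-6-(2-phenylethyl)cyclohexane-1-carboxylate (diastereomer mixture, partly enolised) | COC(=O)C1(OC)C(CCc2ccccc2)CC(=O)C(CCC(C)(C)O)C1=O | intermediate
9 | 3-(3-hydroxy-3-methylbutyl)-1-methoxy-2,4-dioxo-6-(2-phenylethyl)cyclohexane-1-carboxylic acid (diastereomer mixture) | OC(=O)C1(OC)C(CCc2ccccc2)CC(=O)C(CCC(C)(C)O)C1=O | intermediate (not isolated)
10 | 2-(3-hydroxy-3-methylbutyl)-4-methoxy-5-(2-phenylethyl)cyclohexane-1,3-dione (diastereomer mixture, enolised) | COC1C(CCc2ccccc2)CC(=O)C(CCC(C)(C)O)C1=O | intermediate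
11 | 6-methoxy-2-[3-methyl-3-(trimethylsilyloxy)butyl]-5-(2-phenylethyl)-1,3-bis(trimethylsilyloxy)cyclohexa-1,3-diene (diastereomer mixture) | COC1C(CCc2ccccc2)C=C(O[Si](C)(C)C)C(CCC(C)(C)O[Si](C)(C)C)=C1O[Si](C)(C)C | intermediate
12 | 4-methoxy-2-[3-methyl-3-(trimethylsilyloxy)butyl]-5-(2-phenylethyl)-1,3-bis(trimethylsilyloxy)benzene | COc1c(CCc2ccccc2)cc(O[Si](C)(C)C)c(CCC(C)(C)O[Si](C)(C)C)c1O[Si](C)(C)C | intermediate (not isolated)
13 | 2-(3-hydroxy-3-methylbutyl)-4-methoxy-5-(2-phenylethyl)benzene-1,3-diol | COc1c(O)c(CCC(C)(C)O)c(O)cc1CCc1ccccc1 | intermediate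
14 | 4-[2,3,6-trimethoxy-4-(2-phenylethyl)phenyl]-2-methylbutan-2-ol (achiral) | COc1cc(CCc2ccccc2)c(OC)c(OC)c1CCC(C)(C)O | target

Total step count: 7. Longest linear sequence: 7 steps (1 and 2 to 14); malonate 6 is purchased.

Steps most likely to fail

Step 3. The hindered tertiary methoxymalonate anion may add too slowly, or the Michael equilibrium may lie on the side of the enone while methoxide-driven self-condensation and isomerisation of the enone consume it. The fallback sets out from 5 and comes back at 10, replacing steps 3 and 4. It makes the same two bonds with a neutral mono-ester donor and a separate ring closure. Methyl methoxyacetate is converted with LDA and TMSCl in THF at −78 °C into 1,2-dimethoxy-1-(trimethylsilyloxy)ethene F1. Enone 5 is capped with TMSCl and imidazole in DMF to give (E)-9-methyl-1-phenyl-9-(trimethylsilyloxy)dec-3-en-5-one F2. Mukaiyama–Michael addition of F1 to F2 (catalytic TMSOTf, CH2Cl2, −78 °C) should give methyl 2-methoxy-9-methyl-3-(2-phenylethyl)-5,9-bis(trimethylsilyloxy)dec-4-enoate F3. Citric acid in MeOH unmasks this to methyl 9-hydroxy-2-methoxy-9-methyl-5-oxo-3-(2-phenylethyl)decanoate F4. t-BuOK in THF then closes C5–C6 by Claisen condensation of the C6 enolate onto the ester, as in the cyclisation of 5-oxoalkanoates to cyclohexane-1,3-diones, and delivers dione 10.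

Step 5. The second enolisation may stall at the vinylogous silyl ester, the dienol ether may hydrolyse on handling, or silyl-triflate-assisted loss of the C4 methoxy group as methanol may aromatise the ring without oxidation and delete that oxygen. The fallback sets out from 10 and comes back at 13, replacing steps 5 and 6. It avoids enol silanes and Lewis acid altogether: Pd/C-catalysed acceptorless dehydrogenation (Pd/C, K2CO3, N,N-dimethylacetamide, 150 °C, argon sweep), a known type of cyclohexanone-to-phenol dehydrogenation, would convert the potassium enolate of 10 into 13 with loss of hydrogen in a basic medium. The crude phenoxide solution can be methylated directly as in step 7. This fallback makes no new compound (F0).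

Step 4. Saponification of the hindered quaternary ester may be slow enough for retro-Claisen opening to compete, or the acidification needed for decarboxylation may trigger attack of the tertiary hydroxyl on the enolised dione. The fallback sets out from 8 and comes back at 10. It is a Krapcho-type dealkoxycarbonylation (LiCl, H2O, DMSO, 130 °C): chloride removes the ester methyl group by SN2 attack and the resulting carboxylate loses CO2, so neither hydroxide nor added acid is used. This fallback makes no new compound (F0).

Further compounds
F1 | step 3 | 1,2-dimethoxy-1-(trimethylsilyloxy)ethene (E/Z mixture) | COC=C(OC)O[Si](C)(C)C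
F2 | step 3 | (E)-9-methyl-1-phenyl-9-(trimethylsilyloxy)dec-3-en-5-one | CC(C)(O[Si](C)(C)C)CCCC(=O)/C=C/CCc1ccccc1
F3 | step 3 | methyl 2-methoxy-9-methyl-3-(2-phenylethyl)-5,9-bis(trimethylsilyloxy)dec-4-enoate (diastereomer mixture) | COC(=O)C(OC)C(CCc1ccccc1)C=C(O[Si](C)(C)C)CCCC(C)(C)O[Si](C)(C)C
F4 | step 3 | methyl 9-hydroxy-2-methoxy-9-methyl-5-oxo-3-(2-phenylethyl)decanoate (diastereomer mixture) | COC(=O)C(OC)C(CCc1ccccc1)CC(=O)CCCC(C)(C)O
F0 | step 5 | none | none
F0 | step 4 | none | none
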